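## Retrosynthetic overview

1. The ester is made last by Steglich acylation of (R)-shikonin (18) with 3-hydroxy-3-methylbutanoic acid; 18 comes from its 5,8-bis(MOM) ether 17 by mild acid.
2. The quinone ring (C1–C2–C3–C4–C4a–C8a) is closed last, on the preformed benzenoid ring, by forming the C2–C3 bond: the enolate of the C4 acetyl group (C3) opens an α,β-epoxy ketone at C2, followed by aromatising tautomerisation and oxidation in the same flask.
3. Enabling feature: the trans-oxirane spanning C2 and C1′ next to the C1 ketone. Its O–C2 bond is not in the target; its strain and the α-keto activation make C2 an SN2 electrophile, while the untouched C1′–O bond carries the (R) stereocentre, set earlier by Sharpless epoxidation.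
4. The epoxy diketone 13 comes from methyl 2,5-bis(methoxymethoxy)benzoate by ortho-magnesiation, addition to epoxy aldehyde 6 (phthalide 11 as a temporary ring), MeLi opening and oxidation; 6 comes from propargyl alcohol and prenyl bromide via the E-dienol.
5. Ring order: benzenoid ring (starting material) → oxirane (temporary) → lactone (temporary) → quinone ring (step 9).

Key step: step 9

Remark: locants C1–C4, C4a, C8a denote the quinone ring and C1′ the side-chain carbinol carbon; the naphthazarin tautomers interconvert rapidly and are treated as the one compound drawn in the target structure.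

## Route

Step 1
Reactants: 1 propargyl alcohol; 2 prenyl bromide (1-bromo-3-methylbut-2-ene)
Product: 3 6-methylhept-5-en-2-yn-1-ol
Conditions: CuI (cat.), n-Bu4NI (cat.), K2CO3, DMF, rt
Reagents that add atoms: none
Why: Copper-catalysed coupling of a terminal alkyne with an allylic bromide (Jeffery-type alkynylcopper allylation) should join the acetylide to the primary carbon of the prenyl unit under conditions too mild to isomerise the skipped enyne.

Step 2
Reactants: 3 6-methylhept-5-en-2-yn-1-ol
Product: 4 (2E)-6-methylhepta-2,5-dien-1-ol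
Conditions: LiAlH4, THF, 0 °C → reflux; Fieser work-up
Reagents that add atoms: none
Why: Hydroxyl-directed trans-hydroalumination of the propargylic alcohol (LiAlH4 reduction) should give only the E-allylic alcohol and leave the isolated trisubstituted alkene untouched.

Step 3
Reactants: 4 (2E)-6-methylhepta-2,5-dien-1-ol
Product: 5 [(2R,3R)-3-(3-methylbut-2-en-1-yl)oxiran-2-yl]methanol
Conditions: Ti(OiPr)4 (10 mol %), D-(−)-diethyl tartrate (12 mol %), t-BuOOH, 4 Å MS, CH2Cl2, −20 °C
Reagents that add atoms: tert-butyl hydroperoxide CC(C)(C)OO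
Why: Sharpless asymmetric epoxidation with the D-tartrate/titanium catalyst delivers oxygen to one face of the allylic alcohol double bond, setting both oxirane carbons as R (C3 is the later C1′), while the remote alkene, lacking a directing hydroxyl, should not react.

Step 4
Reactants: 5 [(2R,3R)-3-(3-methylbut-2-en-1-yl)oxiran-2-yl]methanol
Product: 6 (2S,3R)-3-(3-methylbut-2-en-1-yl)oxirane-2-carbaldehyde
Conditions: TEMPO (10 mol %), PhI(OAc)2, CH2Cl2, rt
Reagents that add atoms: none
Why: TEMPO/PhI(OAc)2 (oxoammonium) oxidation stops at the aldehyde under nearly neutral conditions, so the oxirane, its α-carbon and the alkene should stay intact (the descriptor at C2 changes by CIP rules only).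

Step 5
Reactants: 7 methyl 2,5-dihydroxybenzoate
Product: 8 methyl 2,5-bis(methoxymethoxy)benzoate
Conditions: NaH, MOMCl, DMF, 0 °C → rt
Reagents that add atoms: chloromethyl methyl ether (MOMCl) COCCl
Why: Williamson etherification of both phenoxides gives MOM acetals that assist the later metalation, survive the organometallic and basic steps, and are removable with dilute acid.

Step 6
Reactants: 8 methyl 2,5-bis(methoxymethoxy)benzoate; 6 (2S,3R)-3-(3-methylbut-2-en-1-yl)oxirane-2-carbaldehyde
Product: 11 4,7-bis(methoxymethoxy)-3-[(2S,3R)-3-(3-methylbut-2-en-1-yl)oxiran-2-yl]isobenzofuran-1(3H)-one (both C-3 epimers), via arylmagnesium chloride 9 (not isolated), via magnesium alkoxide 10 (not isolated)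
Conditions: TMPMgCl·LiCl, THF, 0 °C; then 6, −30 → 0 °C; aq. NH4Cl
Reagents that add atoms: none
Why: Directed ortho-magnesiation with the Knochel–Hauser base should occur at the only position flanked by both the ester and a MOM ether, and Grignard addition to 6 followed by lactonisation of the alkoxide onto the neighbouring ester gives the phthalide, whose new carbinol centre forms as an inconsequential epimer mixture because it is oxidised in step 8.

Step 7
Reactants: 11 phthalide from step 6
Product: 12 1-[2-{hydroxy[(2R,3R)-3-(3-methylbut-2-en-1-yl)oxiran-2-yl]methyl}-3,6-bis(methoxymethoxy)phenyl]ethan-1-one (carbinol epimers; in equilibrium with its cyclic hemiketal)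
Conditions: MeLi (1.05 equiv), THF, −78 °C; then H2O
Reagents that add atoms: methyllithium [Li]C
Why: Nucleophilic acyl addition of one equivalent of MeLi to the lactone at −78 °C should stop at the lithium hemiketalate, which on work-up gives the methyl ketone and frees the secondary alcohol, the oxirane being inert to MeLi at this temperature.

Step 8
Reactants: 12 hydroxy ketone from step 7
Product: 13 1-{2-[(2S,3R)-3-(3-methylbut-2-en-1-yl)oxirane-2-carbonyl]-3,6-bis(methoxymethoxy)phenyl}ethan-1-one
Conditions: Dess–Martin periodinane, pyridine, CH2Cl2, 0 °C → rt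
Reagents that add atoms: none
Why: Dess–Martin oxidation of the secondary alcohol, drawn out of the hemiketal equilibrium (the hemiketal carbon has no C–H), gives the α,β-epoxy ketone under buffered conditions that should not open the oxirane.

Step 9
Reactants: 13 epoxy diketone from step 8
Product: 17 2-[(1R)-1-hydroxy-4-methylpent-3-en-1-yl]-5,8-bis(methoxymethoxy)naphthalene-1,4-dione, via lithium enolate 14 (not isolated), via ring-closed lithium alkoxide 15 (not isolated), via hydroquinone 16 (not isolated)
Conditions: LiHMDS (2.5 equiv), THF, −78 → 0 °C; AcOH; then Ag2O, MgSO4, rt (one pot)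
Reagents that add atoms: none
Why: Proposed new method: LiHMDS deprotonates only the acetyl methyl group (C3) to give enolate 14, whose carbon attacks C2, the oxirane carbon α to the C1 ketone, anti to the C2–O bond, so that the strained C2–O bond breaks, the C2–C3 bond forms and the ring C1–C2–C3–C4–C4a–C8a closes in a 6-(enolendo)-exo-tet mode to give alkoxide 15. Excess base enolises 15 at once to the aromatic naphthalene-1,4-diolate, which can no longer undergo retro-aldol cleavage; AcOH then gives hydroquinone 16 and Ag2O oxidises it in the same flask to quinone 17. The closest known reactions are the intramolecular alkylation of ketone enolates by epoxides (Stork-type epoxide cyclisation) and the SN2 opening of α,β-epoxy ketones at Cα by soft nucleophiles; their combination in an aromatising ring closure is the untested part. No new stereocentre survives: C1′ stays R because its C–O bond is never broken, and the transient centre at C2 (formed with inversion) is erased by enolisation. The step needs C-alkylation at C2 rather than aldol addition to the C1 carbonyl (5-(enolendo)-exo-trig, disfavoured and reversible), O-alkylation, or attack at C1′ (7-endo); this should be secured by the α-keto activation of C2, the exo mode of opening, the irreversibility of the strain-releasing alkylation, and the flanking MOM ethers, which twist both acyl groups out of the arene plane and stack them so that C3 lies over C2.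

Step 10
Reactants: 17 quinone from step 9
Product: 18 (R)-shikonin, 5,8-dihydroxy-2-[(1R)-1-hydroxy-4-methylpent-3-en-1-yl]naphthalene-1,4-dione
Conditions: 3 M aq. HCl, THF, 0 °C → rt
Reagents that add atoms: none
Why: Acid hydrolysis of the two aryl MOM acetals, activated by the peri carbonyl groups, should proceed under conditions mild enough for the side chain because the electron-poor quinone ring disfavours ionisation at C1′.

Step 11
Reactants: 18 (R)-shikonin; 19 3-hydroxy-3-methylbutanoic acid
Product: 20 β-HIVS, (1R)-1-(5,8-dihydroxy-1,4-dioxo-1,4-dihydronaphthalen-2-yl)-4-methylpent-3-en-1-yl 3-hydroxy-3-methylbutanoate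
Conditions: DCC, DMAP (cat.), CH2Cl2, 0 °C → rt
Reagents that add atoms: none
Why: Steglich esterification should acylate only the secondary side-chain hydroxyl, since the peri phenols are locked in hydrogen bonds to the quinone carbonyls and the tertiary hydroxyl of the acid is too hindered to compete, and C1′ is not touched so its R configuration is retained.

## Compound list

1 | propargyl alcohol | C#CCO | starting material
2 | prenyl bromide (1-bromo-3-methylbut-2-ene) | CC(C)=CCBr | starting material
3 | 6-methylhept-5-en-2-yn-1-ol | CC(C)=CCC#CCO | intermediate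
4 | (2E)-6-methylhepta-2,5-dien-1-ol | CC(C)=CC/C=C/CO | intermediate
5 | [(2R,3R)-3-(3-methylbut-2-en-1-yl)oxiran-2-yl]methanol | OC[C@H]1O[C@@H]1CC=C(C)C | intermediate
6 | (2S,3R)-3-(3-methylbut-2-en-1-yl)oxirane-2-carbaldehyde | O=C[C@H]1O[C@@H]1CC=C(C)C | intermediate
7 | methyl 2,5-dihydroxybenzoate | COC(=O)c1cc(O)ccc1O | starting material
8 | methyl 2,5-bis(methoxymethoxy)benzoate | COC(=O)c1cc(OCOC)ccc1OCOC | intermediate
9 | [2-(methoxycarbonyl)-3,6-bis(methoxymethoxy)phenyl]magnesium chloride (LiCl complex, not isolated) | COC(=O)c1c([Mg]Cl)c(OCOC)ccc1OCOC | intermediate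
10 | chloromagnesium alkoxide of methyl 2-{hydroxy[trans-oxiranyl as in 6]methyl}-3,6-bis(methoxymethoxy)benzoate (carbinol epimers, not isolated) | COC(=O)c1c(C(O[Mg]Cl)[C@H]2O[C@@H]2CC=C(C)C)c(OCOC)ccc1OCOC | intermediate
11 | 4,7-bis(methoxymethoxy)-3-[(2S,3R)-3-(3-methylbut-2-en-1-yl)oxiran-2-yl]isobenzofuran-1(3H)-one (C-3 epimers) | O=C1OC([C@H]2O[C@@H]2CC=C(C)C)c2c(OCOC)ccc(OCOC)c12 | intermediate
12 | 1-[2-{hydroxy[(2R,3R)-3-(3-methylbut-2-en-1-yl)oxiran-2-yl]methyl}-3,6-bis(methoxymethoxy)phenyl]ethan-1-one (carbinol epimers; with its cyclic hemiketal) | CC(=O)c1c(OCOC)ccc(OCOC)c1C(O)[C@H]2O[C@@H]2CC=C(C)C | intermediate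
13 | 1-{2-[(2S,3R)-3-(3-methylbut-2-en-1-yl)oxirane-2-carbonyl]-3,6-bis(methoxymethoxy)phenyl}ethan-1-one | CC(=O)c1c(OCOC)ccc(OCOC)c1C(=O)[C@H]2O[C@@H]2CC=C(C)C | intermediate
14 | lithium enolate of 13 at the acetyl group (not isolated) | [Li]OC(=C)c1c(OCOC)ccc(OCOC)c1C(=O)[C@H]2O[C@@H]2CC=C(C)C | intermediate
15 | lithium alkoxide of 2-[(1R)-1-hydroxy-4-methylpent-3-en-1-yl]-5,8-bis(methoxymethoxy)-2,3-dihydronaphthalene-1,4-dione (C-2 transient, not isolated) | CC(C)=CC[C@@H](O[Li])C1CC(=O)c2c(OCOC)ccc(OCOC)c2C1=O | intermediate
16 | 2-[(1R)-1-hydroxy-4-methylpent-3-en-1-yl]-5,8-bis(methoxymethoxy)naphthalene-1,4-diol (not isolated) | CC(C)=CC[C@@H](O)c1cc(O)c2c(OCOC)ccc(OCOC)c2c1O | intermediate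
17 | 2-[(1R)-1-hydroxy-4-methylpent-3-en-1-yl]-5,8-bis(methoxymethoxy)naphthalene-1,4-dione | CC(C)=CC[C@@H](O)C1=CC(=O)c2c(OCOC)ccc(OCOC)c2C1=O | intermediate
18 | (R)-shikonin | CC(C)=CC[C@@H](O)C1=CC(=O)c2c(O)ccc(O)c2C1=O | intermediate
19 | 3-hydroxy-3-methylbutanoic acid | CC(C)(O)CC(=O)O | starting material
20 | β-HIVS, (1R)-1-(5,8-dihydroxy-1,4-dioxo-1,4-dihydronaphthalen-2-yl)-4-methylpent-3-en-1-yl 3-hydroxy-3-methylbutanoate | CC(C)=CC[C@@H](OC(=O)CC(C)(C)O)C1=CC(=O)c2c(O)ccc(O)c2C1=O | target

## Step count and risks

Total steps: 11. Longest linear sequence: 10 steps (steps 1–4, then 6–11, from propargyl alcohol).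

Steps most likely to fail:

**Step 9 (proposed new method).** The enolate may add to the C1 carbonyl instead of C2, or the aldolate may fragment by retro-aldol before it aromatises. The fallback uses known reactions and sets out from 13. Samarium diiodide (THF/MeOH, −90 °C) cleaves the oxirane C2–O bond reductively to give 1-[2-acetyl-3,6-bis(methoxymethoxy)phenyl]-(3R)-3-hydroxy-6-methylhept-5-en-1-one F1. TBSCl/imidazole converts it into the silyl ether F2. Double deprotonation (LDA, 2.2 equiv, −78 °C) and copper(II)-mediated intramolecular oxidative dienolate coupling (CuCl2, DMF/THF) then close the same C2–C3 bond; tautomerisation gives the hydroquinone silyl ether F3, which Ag2O oxidises in the flask to the quinone silyl ether F4. HF·pyridine in THF removes the silyl group, and the route is rejoined at 17.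

**Step 6.** Metalation may occur at another ring position, the ester-bearing arylmagnesium may self-condense, or magnesium salts may open the oxirane during a slow addition. The fallback sets out from 8 and makes the same organometallic by halogen–metal exchange at low temperature. LiOH hydrolysis gives 2,5-bis(methoxymethoxy)benzoic acid F5. Carboxylate-directed ortho-lithiation (s-BuLi/TMEDA, THF, −78 °C) with an iodine quench gives 2-iodo-3,6-bis(methoxymethoxy)benzoic acid F6. MeI/K2CO3 gives methyl 2-iodo-3,6-bis(methoxymethoxy)benzoate F7. I/Mg exchange with i-PrMgCl·LiCl at −40 °C then returns to the route at 9, which is taken on to 11 as in step 6.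

**Step 7.** A second MeLi may add to the ring-opened ketone, or MeLi may deprotonate the lactone C3–H, which would open the oxirane by β-elimination. The fallback sets out from 11. Lithiated methyl phenyl sulfone (2 equiv, THF, −78 °C) adds only once, because the product is held as a stabilised enolate, and gives the β-keto sulfone F8. Reductive desulfonylation with aluminium amalgam (aq. THF) returns to the route at 12.

Further compounds
F1 | step 9 | 1-[2-acetyl-3,6-bis(methoxymethoxy)phenyl]-(3R)-3-hydroxy-6-methylhept-5-en-1-one | CC(=O)c1c(OCOC)ccc(OCOC)c1C(=O)C[C@H](O)CC=C(C)C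
F2 | step 9 | 1-[2-acetyl-3,6-bis(methoxymethoxy)phenyl]-(3R)-3-(tert-butyldimethylsilyloxy)-6-methylhept-5-en-1-one | CC(=O)c1c(OCOC)ccc(OCOC)c1C(=O)C[C@H](O[Si](C)(C)C(C)(C)C)CC=C(C)C
F3 | step 9 | 2-[(1R)-1-(tert-butyldimethylsilyloxy)-4-methylpent-3-en-1-yl]-5,8-bis(methoxymethoxy)naphthalene-1,4-diol | CC(C)=CC[C@@H](O[Si](C)(C)C(C)(C)C)c1cc(O)c2c(OCOC)ccc(OCOC)c2c1O
F4 | step 9 | 2-[(1R)-1-(tert-butyldimethylsilyloxy)-4-methylpent-3-en-1-yl]-5,8-bis(methoxymethoxy)naphthalene-1,4-dione | CC(C)=CC[C@@H](O[Si](C)(C)C(C)(C)C)C1=CC(=O)c2c(OCOC)ccc(OCOC)c2C1=O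
F5 | step 6 | 2,5-bis(methoxymethoxy)benzoic acid | OC(=O)c1cc(OCOC)ccc1OCOC
F6 | step 6 | 2-iodo-3,6-bis(methoxymethoxy)benzoic acid | OC(=O)c1c(I)c(OCOC)ccc1OCOC
F7 | step 6 | methyl 2-iodo-3,6-bis(methoxymethoxy)benzoate | COC(=O)c1c(I)c(OCOC)ccc1OCOC
F8 | step 7 | 1-[2-{hydroxy[(2R,3R)-3-(3-methylbut-2-en-1-yl)oxiran-2-yl]methyl}-3,6-bis(methoxymethoxy)phenyl]-2-(phenylsulfonyl)ethan-1-one | O=C(CS(=O)(=O)c1ccccc1)c1c(OCOC)ccc(OCOC)c1C(O)[C@H]2O[C@@H]2CC=C(C)C
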